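The cyclohexane is closed last, between ring carbon C2 (the CHOH carbon) and ring carbon C1 (the carbon bearing the 1-carboxyvinyl group; numbering as in the name of 30). In an open-chain precursor these atoms are an aldehyde carbon and the β-carbon of a 2-(acyloxymethyl)alk-2-enoate, both electrophilic. SmI2 reverses the polarity of the aldehyde: the ketyl closes the ring 6-exo, sets both new stereocentres, and the samarium enolate then expels pivalate, so the exocyclic methylene of the acrylate appears in the same operation. The acyclic aldehyde draws its adjacent quaternary (methyl, vinyl) and tertiary centres from an enantioselective Ireland–Claisen rearrangement and its acyloxy-bearing centre from a vinylogous Mukaiyama aldol.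

Key step: step 13

Assumption: the absolute sense of induction in steps 2 and 11 and the Z(O) geometry of the boron ketene acetal in step 11 are taken from the accepted models for these reagent classes. If a sense proves opposite, the enantiomeric catalyst or controller is used; if the enolate proves E(O), enolisation is done with Et3N in toluene–hexane instead.

Step 1
Reactants: 1 ethyl 3-methylbut-2-enoate
Product: 2 tert-butyl[(1-ethoxy-3-methylbuta-1,3-dien-1-yl)oxy]dimethylsilane
Conditions: LiN(iPr)2 (1.1 equiv), THF, −78 °C; tBuMe2SiCl, DMPU, −78 °C → rt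
Reagents that add atoms: tert-butyl(chloro)dimethylsilane, CC(C)(C)[Si](C)(C)Cl
Why: γ-deprotonation of the senecioate and O-silylation of the extended enolate (silyl dienol ether formation) should give the nucleophile for the vinylogous aldol; no stereocentre is formed.

Step 2
Reactants: 2 silyl dienol ether; 3 prop-2-enal (acrolein)
Product: 4 ethyl (2E,5S)-5-hydroxy-3-methylhepta-2,6-dienoate
Conditions: SiCl4 (1.1 equiv), (S,S)-binaphthyldiamine-derived bisphosphoramide (5 mol%), iPr2NEt (10 mol%), CH2Cl2, −78 °C; aq. NaHCO3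
Reagents that add atoms: none
Why: a Lewis-base-catalysed vinylogous Mukaiyama aldol should join the γ-carbon of 2 to the aldehyde, the chiral phosphoramide-bound trichlorosilyl cation selecting the aldehyde face that gives the 5S carbinol and the E-enoate.

Step 3
Reactants: 4 hydroxy dienoate
Product: 5 (2E,5S)-3-methylhepta-2,6-diene-1,5-diol
Conditions: iBu2AlH (3.2 equiv), CH2Cl2, −78 → 0 °C; aq. potassium sodium tartrate
Reagents that add atoms: none
Why: 1,2-reduction of the conjugated ester by iBu2AlH should give the E-allylic alcohol without touching the carbinol centre.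

Step 4
Reactants: 6 2-(bromomethyl)prop-2-enoic acid
Product: 8 2-(trimethylsilyl)ethyl 2-(bromomethyl)prop-2-enoate, via 2-(bromomethyl)prop-2-enoyl chloride 7 (not isolated)
Conditions: (COCl)2 (1.2 equiv), DMF (cat.), CH2Cl2, 0 °C → rt; then Me3SiCH2CH2OH (1.1 equiv), 2,6-lutidine (1.2 equiv), CH2Cl2, −20 °C
Reagents that add atoms: 2-(trimethylsilyl)ethanol, C[Si](C)(C)CCO
Why: esterification through the acid chloride with a hindered, non-nucleophilic base should avoid attack on the allylic bromide and installs the fluoride-labile ester that is removed in the last step.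

Step 5
Reactants: 8 bromomethyl acrylate
Product: 9 2-(trimethylsilyl)ethyl 2-{[(2,2-dimethylpropanoyl)oxy]methyl}prop-2-enoate
Conditions: tBuCO2H (1.5 equiv), Cs2CO3 (0.75 equiv), DMF, 0 °C → rt
Reagents that add atoms: 2,2-dimethylpropanoic acid (pivalic acid), CC(C)(C)C(=O)O
Why: allylic substitution of bromide by caesium pivalate (SN2 and SN2' give the same product) should install a leaving group that has no enolisable hydrogen.

Step 6
Reactants: 5 diol; 9 pivaloyloxymethyl acrylate
Product: 10 2-(trimethylsilyl)ethyl (2E,4S,6E)-4,8-dihydroxy-6-methyl-2-{[(2,2-dimethylpropanoyl)oxy]methyl}octa-2,6-dienoate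
Conditions: second-generation Hoveyda–Grubbs catalyst (5 mol%), 9 (3 equiv), 1,4-benzoquinone (10 mol%), CH2Cl2, 40 °C
Reagents that add atoms: none
Why: olefin cross-metathesis of the monosubstituted olefin of 5 with the 1,1-disubstituted acrylate (the trisubstituted olefin of 5 is inert) should give the trisubstituted enoate as the thermodynamically preferred 2E isomer, whose geometry is erased in step 13.

Step 7
Reactants: 11 2-methylprop-2-en-1-ol
Product: 15 3-({[tert-butyl(dimethyl)silyl]oxy}methyl)but-3-enoic acid, via dilithiated methallyl alkoxide 12 (not isolated), via dilithium alkoxide carboxylate 13 (not isolated), via lithium silyloxy carboxylate 14 (not isolated)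
Conditions: nBuLi (2.2 equiv), TMEDA, Et2O–hexane, 0 °C → rt; CO2 (g), −78 °C; tBuMe2SiCl (1.2 equiv), THF–DMF, 0 °C → rt; 1 M HCl to pH 4, 0 °C
Reagents that add atoms: carbon dioxide, O=C=O; tert-butyl(chloro)dimethylsilane, CC(C)(C)[Si](C)(C)Cl
Why: alkoxide-assisted allylic lithiation gives the dianion, which should be carboxylated at carbon; the more nucleophilic alkoxide is then silylated in preference to the carboxylate, so the γ-hydroxy acid never forms and cannot lactonise.

Step 8
Reactants: 10 diol enoate; 15 butenoic acid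
Product: 16 2-(trimethylsilyl)ethyl (2E,4S,6E)-8-{[3-({[tert-butyl(dimethyl)silyl]oxy}methyl)but-3-enoyl]oxy}-4-hydroxy-6-methyl-2-{[(2,2-dimethylpropanoyl)oxy]methyl}octa-2,6-dienoate
Conditions: PPh3 (1.2 equiv), DIAD (1.2 equiv), THF, 0 °C
Reagents that add atoms: none
Why: Mitsunobu esterification should activate the primary allylic hydroxyl in preference to the hindered secondary one, and its neutral conditions neither conjugate the but-3-enoate nor disturb the allylic pivalate.

Step 9
Reactants: 17 3-methylfuran-2(5H)-one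
Product: 20 (2Z)-4-(acetyloxy)-2-methylbut-2-enoic acid, via potassium hydroxy carboxylate 18 (not isolated), via alkoxide carboxylate dianion 19 (not isolated)
Conditions: KOH (1.0 equiv), MeOH–H2O, rt, then evaporation; NaH (1.05 equiv), DMF, 0 °C; Ac2O (1.05 equiv), −20 °C; 1 M HCl to pH 3, 0 °C
Reagents that add atoms: potassium hydroxide, [K+].[OH-]; acetic anhydride, CC(=O)OC(C)=O
Why: saponification of the butenolide fixes the Z geometry, and acetylation of the alkoxide of the dianion (faster than acylation of the carboxylate) should cap the hydroxyl before acidification, so relactonisation is avoided.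

Step 10
Reactants: 16 hydroxy diester; 20 (Z)-acetoxy acid
Product: 22 2-(trimethylsilyl)ethyl (2E,4S,6E)-4-{[(2Z)-4-(acetyloxy)-2-methylbut-2-enoyl]oxy}-8-{[3-({[tert-butyl(dimethyl)silyl]oxy}methyl)but-3-enoyl]oxy}-6-methyl-2-{[(2,2-dimethylpropanoyl)oxy]methyl}octa-2,6-dienoate, via mixed anhydride 21 (not isolated)
Conditions: 20 (1.5 equiv), 2,4,6-Cl3C6H2COCl (1.5 equiv), Et3N (1.5 equiv), toluene, rt, filtration; then 16, toluene, 60 °C, no DMAP
Reagents that add atoms: none
Why: Yamaguchi esterification through the pre-formed, amine-free mixed anhydride and without a nucleophilic catalyst is the variant that should keep an angelate-type Z-acyl group from isomerising, and it acylates the carbinol with retention.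

Step 11
Reactants: 22 triester
Product: 25 (2S,3S,5S,6E)-5-{[(2Z)-4-(acetyloxy)-2-methylbut-2-enoyl]oxy}-2-(3-{[tert-butyl(dimethyl)silyl]oxy}prop-1-en-2-yl)-3-ethenyl-3-methyl-7-{[(2,2-dimethylpropanoyl)oxy]methyl}-8-oxo-8-[2-(trimethylsilyl)ethoxy]oct-6-enoic acid, via boron ketene acetal 23 (not isolated), via acyloxyborane 24 (not isolated)
Conditions: (4R,5R)-2-bromo-4,5-diphenyl-1,3-bis(4-methylbenzenesulfonyl)-1,3,2-diazaborolidine (1.2 equiv, made from the (R,R)-bis-sulfonamide and BBr3 in CH2Cl2, volatiles removed), iPr2NEt (1.5 equiv), CH2Cl2, −78 °C; then 4 °C, 3–5 d; pH 4 aqueous work-up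
Reagents that add atoms: none
Why: in this enantioselective Ireland–Claisen rearrangement, soft enolisation should occur only at the doubly activated CH2 of the but-3-enoate and give the Z(O) boron ketene acetal; the chair [3,3] shift with the E-allyl chain and the 2-propenyl group both equatorial sets the like C2/C3 relationship (tertiary next to quaternary), and the C2-symmetric sulfonamide ligand on boron selects the face that gives 2S,3S.

Step 12
Reactants: 25 acid
Product: 27 2-(trimethylsilyl)ethyl (2E,4S,6S,7S)-4-{[(2Z)-4-(acetyloxy)-2-methylbut-2-enoyl]oxy}-7-(3-{[tert-butyl(dimethyl)silyl]oxy}prop-1-en-2-yl)-6-ethenyl-6-methyl-8-oxo-2-{[(2,2-dimethylpropanoyl)oxy]methyl}oct-2-enoate, via acid chloride 26 (not isolated)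
Conditions: 1-chloro-N,N,2-trimethylprop-1-en-1-amine (1.2 equiv), CH2Cl2, 0 °C; LiAlH(OtBu)3 (1.2 equiv), THF, −78 °C; aq. potassium sodium tartrate
Reagents that add atoms: none
Why: neutral acid chloride formation followed by partial reduction with the hindered hydride should stop at the aldehyde, leave the four esters alone and, at −78 °C without base, preserve the α-stereocentre and the β,γ-position of the olefin.

Step 13
Reactants: 27 aldehyde
Product: 29 2-(trimethylsilyl)ethyl 2-[(1S,2R,3S,4S,6S)-6-{[(2Z)-4-(acetyloxy)-2-methylbut-2-enoyl]oxy}-3-(3-{[tert-butyl(dimethyl)silyl]oxy}prop-1-en-2-yl)-4-ethenyl-2-hydroxy-4-methylcyclohexyl]prop-2-enoate, via samarium enolate 28 (not isolated)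
Conditions: SmI2 (2.2 equiv, 0.1 M in THF, slow addition), HMPA (8 equiv), THF (0.005 M in 27), −78 → −20 °C; sat. aq. NH4Cl
Reagents that add atoms: none
Why: Electron transfer from divalent samarium to the aldehyde gives a ketyl that adds to the β-carbon of the enoate; a second electron turns the α-ester radical into a trivalent samarium enolate, which loses the β-pivaloyloxy group (E1cB) and so delivers the α-methylene ester directly. The closest known reaction type is the SmI2-mediated aldehyde–enoate ketyl–olefin reductive cyclisation, here ended by β-elimination of the samarium enolate instead of protonation. The cyclohexane is closed in the 6-exo-trig mode by the C2–C1 bond. Both new stereocentres should arise in a chair-like transition state in which the samarium-bound ketyl oxygen at C2, the enoate at C1 and the acyloxy group at C6 are equatorial, giving the 1,2-trans and 1,6-trans relationships; the other chair would set the C4 vinyl and C6 acyloxy groups 1,3-diaxial. The step needs reduction of the aldehyde in the presence of three ester-conjugated olefins bearing allylic acyloxy groups; this rests on the faster reduction of the aliphatic aldehyde at −78 °C, slow addition of two equivalents of SmI2 and the absence of a proton source, so that the enolate eliminates and is not protonated.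

Step 14
Reactants: 29 silyl-protected hydroxy ester
Product: 30 2-[(1S,2R,3S,4S,6S)-6-{[(2Z)-4-(acetyloxy)-2-methylbut-2-enoyl]oxy}-4-ethenyl-2-hydroxy-3-(3-hydroxyprop-1-en-2-yl)-4-methylcyclohexyl]prop-2-enoic acid
Conditions: tris(dimethylamino)sulfonium difluorotrimethylsilicate (TASF, 4 equiv), DMF, 0 °C → rt; pH 5 NaH2PO4 buffer, 0 °C
Reagents that add atoms: none
Why: fluoride should cleave the primary silyl ether and fragment the 2-(trimethylsilyl)ethyl ester to the carboxylate under non-acidic conditions, so that neither the acetate nor the enoate esters are touched and the γ-hydroxy acid is released cold at pH 5 without lactonising.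

Compound list
1 | ethyl 3-methylbut-2-enoate | CCOC(=O)C=C(C)C | starting material
2 | tert-butyl[(1-ethoxy-3-methylbuta-1,3-dien-1-yl)oxy]dimethylsilane | CCOC(=CC(C)=C)O[Si](C)(C)C(C)(C)C | intermediate
3 | prop-2-enal | C=CC=O | starting material
4 | ethyl (2E,5S)-5-hydroxy-3-methylhepta-2,6-dienoate | CCOC(=O)/C=C(\C)C[C@H](O)C=C | intermediate
5 | (2E,5S)-3-methylhepta-2,6-diene-1,5-diol | OC/C=C(\C)C[C@H](O)C=C | intermediate
6 | 2-(bromomethyl)prop-2-enoic acid | C=C(CBr)C(=O)O | starting material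
7 | 2-(bromomethyl)prop-2-enoyl chloride | C=C(CBr)C(=O)Cl | intermediate
8 | 2-(trimethylsilyl)ethyl 2-(bromomethyl)prop-2-enoate | C=C(CBr)C(=O)OCC[Si](C)(C)C | intermediate
9 | 2-(trimethylsilyl)ethyl 2-{[(2,2-dimethylpropanoyl)oxy]methyl}prop-2-enoate | C=C(COC(=O)C(C)(C)C)C(=O)OCC[Si](C)(C)C | intermediate
10 | 2-(trimethylsilyl)ethyl (2E,4S,6E)-4,8-dihydroxy-6-methyl-2-{[(2,2-dimethylpropanoyl)oxy]methyl}octa-2,6-dienoate | OC/C=C(\C)C[C@H](O)/C=C(\COC(=O)C(C)(C)C)C(=O)OCC[Si](C)(C)C | intermediate
11 | 2-methylprop-2-en-1-ol | C=C(C)CO | starting material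
12 | dilithiated methallyl alkoxide (lithium 2-(lithiomethyl)prop-2-en-1-olate) | [Li]CC(=C)CO[Li] | intermediate
13 | dilithium 3-(oxidomethyl)but-3-enoate | [Li]OCC(=C)CC(=O)O[Li] | intermediate
14 | lithium 3-({[tert-butyl(dimethyl)silyl]oxy}methyl)but-3-enoate | C=C(CO[Si](C)(C)C(C)(C)C)CC(=O)O[Li] | intermediate
15 | 3-({[tert-butyl(dimethyl)silyl]oxy}methyl)but-3-enoic acid | C=C(CO[Si](C)(C)C(C)(C)C)CC(=O)O | intermediate
16 | 2-(trimethylsilyl)ethyl (2E,4S,6E)-8-{[3-({[tert-butyl(dimethyl)silyl]oxy}methyl)but-3-enoyl]oxy}-4-hydroxy-6-methyl-2-{[(2,2-dimethylpropanoyl)oxy]methyl}octa-2,6-dienoate | C=C(CO[Si](C)(C)C(C)(C)C)CC(=O)OC/C=C(\C)C[C@H](O)/C=C(\COC(=O)C(C)(C)C)C(=O)OCC[Si](C)(C)C | intermediate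
17 | 3-methylfuran-2(5H)-one | CC1=CCOC1=O | starting material
18 | potassium (2Z)-4-hydroxy-2-methylbut-2-enoate | [K+].[O-]C(=O)/C(C)=C\CO | intermediate
19 | potassium sodium (2Z)-2-methyl-4-oxidobut-2-enoate | [Na+].[K+].[O-]C/C=C(/C)C(=O)[O-] | intermediate
20 | (2Z)-4-(acetyloxy)-2-methylbut-2-enoic acid | CC(=O)OC/C=C(/C)C(=O)O | intermediate
21 | (2Z)-4-(acetyloxy)-2-methylbut-2-enoic 2,4,6-trichlorobenzoic anhydride | CC(=O)OC/C=C(/C)C(=O)OC(=O)c1c(Cl)cc(Cl)cc1Cl | intermediate
22 | 2-(trimethylsilyl)ethyl (2E,4S,6E)-4-{[(2Z)-4-(acetyloxy)-2-methylbut-2-enoyl]oxy}-8-{[3-({[tert-butyl(dimethyl)silyl]oxy}methyl)but-3-enoyl]oxy}-6-methyl-2-{[(2,2-dimethylpropanoyl)oxy]methyl}octa-2,6-dienoate | C=C(CO[Si](C)(C)C(C)(C)C)CC(=O)OC/C=C(\C)C[C@H](OC(=O)/C(C)=C\COC(C)=O)/C=C(\COC(=O)C(C)(C)C)C(=O)OCC[Si](C)(C)C | intermediate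
23 | Z(O) boron ketene acetal of 22, boron carrying the (4R,5R)-4,5-diphenyl-1,3-bis(4-methylbenzenesulfonyl)-1,3,2-diazaborolidine ring | C=C(CO[Si](C)(C)C(C)(C)C)/C=C(\OB1N(S(=O)(=O)c2ccc(C)cc2)[C@H](c2ccccc2)[C@@H](c2ccccc2)N1S(=O)(=O)c1ccc(C)cc1)OC/C=C(\C)C[C@H](OC(=O)/C(C)=C\COC(C)=O)/C=C(\COC(=O)C(C)(C)C)C(=O)OCC[Si](C)(C)C | intermediate
24 | acyloxyborane of 25 (carboxylate bound to the same diazaborolidine boron) | C=C[C@](C)(C[C@H](OC(=O)/C(C)=C\COC(C)=O)/C=C(\COC(=O)C(C)(C)C)C(=O)OCC[Si](C)(C)C)[C@@H](C(=C)CO[Si](C)(C)C(C)(C)C)C(=O)OB1N(S(=O)(=O)c2ccc(C)cc2)[C@H](c2ccccc2)[C@@H](c2ccccc2)N1S(=O)(=O)c1ccc(C)cc1 | intermediate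
25 | (2S,3S,5S,6E)-5-{[(2Z)-4-(acetyloxy)-2-methylbut-2-enoyl]oxy}-2-(3-{[tert-butyl(dimethyl)silyl]oxy}prop-1-en-2-yl)-3-ethenyl-3-methyl-7-{[(2,2-dimethylpropanoyl)oxy]methyl}-8-oxo-8-[2-(trimethylsilyl)ethoxy]oct-6-enoic acid | C=C[C@](C)(C[C@H](OC(=O)/C(C)=C\COC(C)=O)/C=C(\COC(=O)C(C)(C)C)C(=O)OCC[Si](C)(C)C)[C@@H](C(=C)CO[Si](C)(C)C(C)(C)C)C(=O)O | intermediate
26 | acid chloride of 25 | C=C[C@](C)(C[C@H](OC(=O)/C(C)=C\COC(C)=O)/C=C(\COC(=O)C(C)(C)C)C(=O)OCC[Si](C)(C)C)[C@@H](C(=C)CO[Si](C)(C)C(C)(C)C)C(=O)Cl | intermediate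
27 | 2-(trimethylsilyl)ethyl (2E,4S,6S,7S)-4-{[(2Z)-4-(acetyloxy)-2-methylbut-2-enoyl]oxy}-7-(3-{[tert-butyl(dimethyl)silyl]oxy}prop-1-en-2-yl)-6-ethenyl-6-methyl-8-oxo-2-{[(2,2-dimethylpropanoyl)oxy]methyl}oct-2-enoate | C=C[C@](C)(C[C@H](OC(=O)/C(C)=C\COC(C)=O)/C=C(\COC(=O)C(C)(C)C)C(=O)OCC[Si](C)(C)C)[C@@H](C(=C)CO[Si](C)(C)C(C)(C)C)C=O | intermediate
28 | cyclised bis(diiodosamarium) species: trivalent samarium alkoxide at ring C2 and samarium ester enolate still carrying the pivaloyloxymethyl group | C=C[C@]1(C)C[C@H](OC(=O)/C(C)=C\COC(C)=O)[C@@H](C(COC(=O)C(C)(C)C)=C(O[Sm](I)I)OCC[Si](C)(C)C)[C@H](O[Sm](I)I)[C@@H]1C(=C)CO[Si](C)(C)C(C)(C)C | intermediate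
29 | 2-(trimethylsilyl)ethyl 2-[(1S,2R,3S,4S,6S)-6-{[(2Z)-4-(acetyloxy)-2-methylbut-2-enoyl]oxy}-3-(3-{[tert-butyl(dimethyl)silyl]oxy}prop-1-en-2-yl)-4-ethenyl-2-hydroxy-4-methylcyclohexyl]prop-2-enoate | C=C[C@]1(C)C[C@H](OC(=O)/C(C)=C\COC(C)=O)[C@@H](C(=C)C(=O)OCC[Si](C)(C)C)[C@H](O)[C@@H]1C(=C)CO[Si](C)(C)C(C)(C)C | intermediate
30 | 2-[(1S,2R,3S,4S,6S)-6-{[(2Z)-4-(acetyloxy)-2-methylbut-2-enoyl]oxy}-4-ethenyl-2-hydroxy-3-(3-hydroxyprop-1-en-2-yl)-4-methylcyclohexyl]prop-2-enoic acid | C=C[C@]1(C)C[C@H](OC(=O)/C(C)=C\COC(C)=O)[C@@H](C(=C)C(=O)O)[C@H](O)[C@@H]1C(=C)CO | target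

Total step count: 14. Longest linear sequence: 10 steps (1, 2, 3, 6, 8, 10, 11, 12, 13, 14).

Steps most likely to fail

Step 13 (key step). Electron transfer to the acyloxy-substituted enoates (loss of the ring C6 ester or of the side-chain acetate) may compete with ketyl formation, and the closure may pass partly through the other chair. The fallback sets out from 27 and avoids electron transfer altogether. Bu3SnH and AIBN in benzene at 80 °C should add the stannyl radical reversibly to the aldehyde oxygen; the O-stannyl ketyl cyclises 6-exo onto the enoate and the α-ester radical takes hydrogen from the stannane. Aqueous KF work-up then gives the saturated β-pivaloyloxy ester, 2-(trimethylsilyl)ethyl 2-[(1S,2R,3S,4S,6S)-cyclohexyl]-3-[(2,2-dimethylpropanoyl)oxy]propanoate F1, as a mixture at the new α-carbon. DBU in CH2Cl2 at 0 °C then eliminates pivalate (E1cB) and the route is rejoined at 29.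

Step 11. Soft enolisation may be incomplete or unselective in a substrate with four other ester carbonyls, or the facial control by the boron ligand may erode. The fallback sets out from 22 and uses the classical silyl variant: KN(SiMe3)2 (1.05 equiv) and Me3SiCl in THF–DMPU at −78 °C deprotonate only the most acidic CH2 and give the Z(O) trimethylsilyl ketene acetal F2. On warming to rt it rearranges through the same chair to the trimethylsilyl ester F3, which is hydrolysed on work-up. The relative configuration is fixed by the chair; the absolute one is secured by the existing carbinol centre, because 25 and its (2R,3R,5S) diastereomer F4 are diastereomers and F4 is removed by chromatography. The route is rejoined at 25.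

Step 10. The Z-acyl donor may isomerise to the E isomer during activation, or the deactivated allylic alcohol may acylate too slowly. The fallback sets out from 16 and builds the Z-enoate on the substrate. Carbodiimide esterification (DIC, CH2Cl2, 0 °C) with 2-[bis(2,2,2-trifluoroethoxy)phosphoryl]propanoic acid gives the phosphonate ester of 16, F5. Still–Gennari olefination with 2-oxoethyl acetate (KN(SiMe3)2, 18-crown-6, THF, −78 °C) should then give the Z-trisubstituted enoate, and the route is rejoined at 22.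

Further compounds
F1 | step 13 | 2-(trimethylsilyl)ethyl 2-[(1S,2R,3S,4S,6S)-6-{[(2Z)-4-(acetyloxy)-2-methylbut-2-enoyl]oxy}-3-(3-{[tert-butyl(dimethyl)silyl]oxy}prop-1-en-2-yl)-4-ethenyl-2-hydroxy-4-methylcyclohexyl]-3-[(2,2-dimethylpropanoyl)oxy]propanoate (both epimers at C2 of the propanoate) | C=C[C@]1(C)C[C@H](OC(=O)/C(C)=C\COC(C)=O)[C@@H](C(COC(=O)C(C)(C)C)C(=O)OCC[Si](C)(C)C)[C@H](O)[C@@H]1C(=C)CO[Si](C)(C)C(C)(C)C
F2 | step 11 | Z(O) trimethylsilyl ketene acetal of 22 | C=C(CO[Si](C)(C)C(C)(C)C)/C=C(\O[Si](C)(C)C)OC/C=C(\C)C[C@H](OC(=O)/C(C)=C\COC(C)=O)/C=C(\COC(=O)C(C)(C)C)C(=O)OCC[Si](C)(C)C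
F3 | step 11 | trimethylsilyl ester of 25 | C=C[C@](C)(C[C@H](OC(=O)/C(C)=C\COC(C)=O)/C=C(\COC(=O)C(C)(C)C)C(=O)OCC[Si](C)(C)C)[C@@H](C(=C)CO[Si](C)(C)C(C)(C)C)C(=O)O[Si](C)(C)C
F4 | step 11 | (2R,3R,5S) diastereomer of 25 | C=C[C@@](C)(C[C@H](OC(=O)/C(C)=C\COC(C)=O)/C=C(\COC(=O)C(C)(C)C)C(=O)OCC[Si](C)(C)C)[C@H](C(=C)CO[Si](C)(C)C(C)(C)C)C(=O)O
F5 | step 10 | 2-[bis(2,2,2-trifluoroethoxy)phosphoryl]propanoate ester of 16 (at the secondary hydroxyl, both epimers at the phosphonate carbon) | C=C(CO[Si](C)(C)C(C)(C)C)CC(=O)OC/C=C(\C)C[C@H](OC(=O)C(C)P(=O)(OCC(F)(F)F)OCC(F)(F)F)/C=C(\COC(=O)C(C)(C)C)C(=O)OCC[Si](C)(C)C
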